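The 2,3-dihydrobenzofuran is cut across O1–C2 and C3a–C3, which reveals a chalcone–dihydrochalcone dehydrodimer: isoliquiritigenin and davidigenin. The key step is a copper(II)-mediated oxidative [3+2] coupling of the two unprotected monomers. It exploits the 4-hydroxystyryl ketone of the chalcone, whose phenoxyl radical carries spin on the carbon alpha to the ketone (future C3), and the free position ortho to the phenol oxygen in the alkylphenol ring of davidigenin; the para-quinone methide formed is closed by that oxygen at C2. A chiral bis(oxazoline) on copper, chelated by the 2'-hydroxy ketone beside C3, is proposed to set C3, and C2 follows trans.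

Key step: step 2

Remark: the core is numbered as 2,3-dihydro-1-benzofuran (O1, C2 bearing the 4-hydroxyphenyl group, C3 bearing the aroyl group, C5 bearing the chain); the target is the trans-(2S,3S) isomer. Davidigenin is made from isoliquiritigenin because its commercial supply is less secure.

Step 1
Reactants: 1 isoliquiritigenin
Product: 2 davidigenin
Conditions: H2 (1 atm), 5% Pd/C, EtOAc, rt, stopped after uptake of 1 equiv
Reagents that add atoms: none
Why: Heterogeneous catalytic hydrogenation should saturate the enone C=C much faster than it reduces the electron-rich, hydrogen-bonded 2,4-dihydroxyaryl ketone; no stereocenter is formed.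

Step 2
Reactants: 1 isoliquiritigenin (1.0 equiv); 2 davidigenin (1.2 equiv)
Product: 4 1-(2,4-dihydroxyphenyl)-3-[(2S,3S)-3-(2,4-dihydroxybenzoyl)-2-(4-hydroxyphenyl)-2,3-dihydro-1-benzofuran-5-yl]propan-1-one, via para-quinone methide 3 (not isolated)
Conditions: Cu(OTf)2 (2.3 equiv), (R,R)-t-Bu-box (2.5 equiv), 2,6-lutidine (slow addition), 4 Å MS, MeCN/CH2Cl2, −20 °C, Ar; then aq. Na2EDTA
Reagents that add atoms: none
Why: Proposed new method: chalcone 1 is bound through its 2'-phenoxide and ketone oxygen to square-planar copper(II) carrying the bis(oxazoline), copper(II) with 2,6-lutidine removes one electron and one proton from the 4-hydroxyphenyl groups of both partners, and the chelated radical of 1, which has spin on the carbon alpha to the ketone, bonds there to the carbon ortho to the phenoxyl oxygen of 2; tautomerisation of the resulting cyclohexadienone gives para-quinone methide 3, whose ortho-phenol adds to the methide carbon. The closest known reaction type is the racemic silver(I) oxide or peroxidase 8–5 oxidative dehydrodimerisation of 4-hydroxycinnamates and 4-hydroxystilbenes to trans-2-aryl-2,3-dihydrobenzofurans, together with its variant in which a chiral auxiliary on the carbonyl beside the coupling carbon induces asymmetry and the copper(II)–amine oxidative coupling of chelating naphthols. The dihydrofuran ring closes by 5-exo-trig oxa-1,6-addition. C3 is set in the C–C coupling by the ligand, since in the established square-planar model for copper(II) bis(oxazoline) chelates of s-cis α,β-unsaturated acyl donors the (R,R)-ligand covers the re face of the alpha carbon and leaves the si face open, which gives 3S; C2 is set by the substrate, the phenol adding anti to the aroyl group to give the trans ring (2S), which is also the more stable isomer. The step needs cross- instead of homo-coupling and C–C instead of C–O coupling: the electron-poor chelated radical of 1 is polarity-matched with the electron-rich alkylphenoxyl radical of 2, the para position of 2 carries the chain, and only the ortho C–C adduct can rearomatise and be trapped irreversibly by ring closure. It also needs every molecule of 1 to be copper-bound when it couples, which the slight excess of the complex over all 2-hydroxyaryl ketone units is meant to secure.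

Compound list
1 | isoliquiritigenin, (E)-1-(2,4-dihydroxyphenyl)-3-(4-hydroxyphenyl)prop-2-en-1-one | O=C(/C=C/c1ccc(O)cc1)c1ccc(O)cc1O | starting material
2 | davidigenin, 1-(2,4-dihydroxyphenyl)-3-(4-hydroxyphenyl)propan-1-one | O=C(CCc1ccc(O)cc1)c1ccc(O)cc1O | intermediate
3 | para-quinone methide, (2R)-1-(2,4-dihydroxyphenyl)-2-{5-[3-(2,4-dihydroxyphenyl)-3-oxopropyl]-2-hydroxyphenyl}-3-(4-oxocyclohexa-2,5-dien-1-ylidene)propan-1-one, drawn without copper | O=C(CCc1ccc(O)c(c1)[C@H](C(=O)c1ccc(O)cc1O)C=C1C=CC(=O)C=C1)c1ccc(O)cc1O | intermediate
4 | 1-(2,4-dihydroxyphenyl)-3-[(2S,3S)-3-(2,4-dihydroxybenzoyl)-2-(4-hydroxyphenyl)-2,3-dihydro-1-benzofuran-5-yl]propan-1-one (trans) | O=C(CCc1ccc2c(c1)[C@H](C(=O)c1ccc(O)cc1O)[C@@H](c1ccc(O)cc1)O2)c1ccc(O)cc1O | target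

Total step count: 2
Longest linear sequence: 2 steps (1 → 2 → 4)

Steps most likely to fail (the route has only two steps, so both are listed):

1. Step 2. Coupling may take place between radicals that are not bound to copper, so the two faces of the alpha carbon are not differentiated. Homo-coupling of the chalcone, C–O coupling, over-oxidation, and base-induced ring opening of the product by loss of the phenoxide from C2 may also compete. If the sense of induction is opposite to the model, the (S,S)-ligand is taken. Fallback with known chemistry: setting out from 1 and 2, the classical racemic 8–5 oxidative cross-coupling is run with Ag2O in dry acetone/toluene at rt in the dark, with 2 in excess to suppress the chalcone homodimer. This should give the racemic trans-dihydrobenzofuran F1, the trans relationship arising from the same substrate-controlled ring closure. The enantiomers of F1 are then separated by preparative chromatography on an amylose tris(3,5-dimethylphenylcarbamate) stationary phase. The (2S,3S)-enantiomer would be identified by comparing its electronic circular dichroism with a calculated spectrum, and the fallback comes back to the route at 4.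

2. Step 1. Over-reduction may occur on prolonged contact with the catalyst: reduction of the aryl ketone followed by hydrogenolysis of the benzylic alcohol. Fallback: instead of setting out from 1, commercial resorcinol (Oc1cccc(O)c1) and 3-(4-hydroxyphenyl)propanoic acid (O=C(O)CCc1ccc(O)cc1) are joined by Friedel–Crafts acylation in BF3·OEt2 at about 85 °C. Acylation para to one hydroxyl and ortho to the other should give davidigenin directly, and the fallback comes back to the route at 2.

Further compounds
F1 | step 2 | racemic trans-dihydrobenzofuran, 1:1 mixture of 4 and its (2R,3R)-enantiomer | O=C(CCc1ccc2c(c1)[C@H](C(=O)c1ccc(O)cc1O)[C@@H](c1ccc(O)cc1)O2)c1ccc(O)cc1O.O=C(CCc1ccc2c(c1)[C@@H](C(=O)c1ccc(O)cc1O)[C@H](c1ccc(O)cc1)O2)c1ccc(O)cc1O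
F0 | step 1 | none | none
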